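The plan rests on the 1,3-diene made up of the lactone C3=C4 bond and the E-CH=CH arm between lactone C3 and ring B C6. It is read as the hallmark of a ring-closing enyne metathesis: lactone C4 and the arm carbon on ring B C6 begin as one alkene, lactone C3 and the inner arm carbon as a terminal alkyne held by the lactone ester. A single operation closes the butenolide and transfers ring B to the arm. The precursor is the propiolate of an E-allylic alcohol with the ring B triol on the alkene and the methylbutenyl side chain on the carbinol carbon; ring A arrives later by Julia–Kocienski olefination.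

Key step: step 15

Remarks on the chemistry
- Atom labels: lactone O1, C2 (C=O), C3, C4, C5; ring B C1 (CMe2), C3 (CH–O), C5 (C(Me)OH), C6 (quaternary carbinol carrying the arm).
- Abbreviations: TBS = tert-butyldimethylsilyl; PT = 1-phenyl-1H-tetrazol-5-yl; RA = (R)-4-(TBS-oxy)-2,6,6-trimethylcyclohex-1-en-1-yl; RB = 4-(TBS-oxy)-1,2-dihydroxy-2,6,6-trimethylcyclohexyl with 1-OH and 4-OTBS cis and 2-OH trans to both, (1R,2R,4S) when C1 carries an alkenyl group (the same arrangement is labelled 1S when C1 carries an alkynyl group).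
- Assumption: the carbinol carbon made in step 12 (later lactone C5) is carried as both epimers, because it becomes sp2 in step 16; it is left undefined in the SMILES of 16, 17, 19, 20 and 22.
- In ring B the 5-OH is anti and the 6-OH syn to the 3-oxygen (a trans-diaxial 5,6-diol). Acetylide addition to a 5-hydroxy-6-ketone would be expected to give the cis-diol, so the diol is set by hydroxyl-directed epoxidation and trans-diaxial hydrolysis (steps 7 and 8).
- The exocyclic lactone alkene is made by bromination and dehydrobromination; an allylic selenoxide at lactone C5 would be prone to [2,3]-shift.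
- In the metathesis precursor the two tertiary hydroxyls stay free and the only other alkene is a trisubstituted allylic silyl ether.

Step 1
Reactants: 1 ketoisophorone
Product: 2 (R)-levodione, (6R)-2,2,6-trimethylcyclohexane-1,4-dione
Conditions: old yellow enzyme 1 (ene-reductase), NADP+ (cat.), glucose dehydrogenase, D-glucose, phosphate buffer pH 6.5, 30 °C
Reagents that add atoms: none
Why: Enzymatic asymmetric conjugate reduction of the enedione C=C (ene-reductase, for which this dione is a standard substrate) should set the methyl-bearing centre as R, and the slightly acidic buffer limits its enolisation.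

Step 2
Reactants: 2 (R)-levodione
Product: 3 (4R,6R)-actinol, (4R,6R)-4-hydroxy-2,2,6-trimethylcyclohexanone
Conditions: LiBH(s-Bu)3 (1.05 equiv), THF, −78 °C; H2O
Reagents that add atoms: none
Why: Chemoselective hydride reduction of the unhindered C4 ketone, in which the bulky borohydride should attack equatorially, away from the gem-dimethyl methyl that is syn-axial to C4, giving the axial 4R alcohol trans to the 6-methyl while the doubly flanked C1 carbonyl is left.

Step 3
Reactants: 3 (4R,6R)-actinol
Product: 4 (4R,6R)-4-(TBS-oxy)-2,2,6-trimethylcyclohexanone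
Conditions: TBSCl, imidazole, DMF, rt
Reagents that add atoms: tert-butyldimethylsilyl chloride, CC(C)(C)[Si](C)(C)Cl
Why: Standard imidazole-promoted silylation of a secondary alcohol, which leaves both stereocentres untouched.

Step 4
Reactants: 4 silyl ether of actinol
Product: 5 (R)-4-(TBS-oxy)-2,6,6-trimethylcyclohex-1-en-1-yl trifluoromethanesulfonate
Conditions: LiN(i-Pr)2, THF, −78 → 0 °C; PhNTf2, −78 → 0 °C
Reagents that add atoms: N-phenylbis(trifluoromethanesulfonimide), O=S(=O)(N(c1ccccc1)S(=O)(=O)C(F)(F)F)C(F)(F)F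
Why: Enol triflate formation, in which only C6 carries an α-hydrogen so that enolisation and O-sulfonylation can give only the tetrasubstituted enol triflate, the C6 stereocentre being erased on purpose.

Step 5
Reactants: 5 enol triflate; 6 trimethylsilylacetylene
Product: 7 (R)-tert-butyldimethyl{[3,5,5-trimethyl-4-(trimethylsilylethynyl)cyclohex-3-en-1-yl]oxy}silane
Conditions: Pd(PPh3)4 (5 mol%), CuI (10 mol%), Et3N, DMF, rt
Reagents that add atoms: none
Why: Sonogashira coupling of the hindered vinyl triflate with a silyl-capped terminal alkyne, which cannot couple twice and leaves the remote stereocentre alone.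

Step 6
Reactants: 7 silylated enyne
Product: 8 (R)-4-ethynyl-3,5,5-trimethylcyclohex-3-en-1-ol
Conditions: Bu4NF, THF, 0 °C → rt
Reagents that add atoms: none
Why: Fluoride-mediated desilylation cleaves both the alkynyl C–Si and the O–Si bond and so frees the hydroxyl that directs step 7.

Step 7
Reactants: 8 enynol
Product: 9 (1S,3S,6S)-6-ethynyl-1,5,5-trimethyl-7-oxabicyclo[4.1.0]heptan-3-ol (epoxide oxygen cis to the hydroxyl)
Conditions: VO(acac)2 (5 mol%), t-BuOOH (1.5 equiv), CH2Cl2, 0 °C → rt
Reagents that add atoms: tert-butyl hydroperoxide, CC(C)(C)OO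
Why: Vanadium-catalysed hydroxyl-directed epoxidation, in which the homoallylic hydroxyl binds the metal peroxide and should deliver oxygen to the tetrasubstituted ring alkene on its own face, setting both epoxide carbons cis to the hydroxyl while the alkyne is inert.

Step 8
Reactants: 9 cis-epoxy alcohol
Product: 10 (1S,2R,4S)-1-ethynyl-2,6,6-trimethylcyclohexane-1,2,4-triol (1-OH and 4-OH cis, 2-OH trans to both)
Conditions: HClO4 (cat.), THF/H2O (3:1), 0 °C → rt
Reagents that add atoms: water, O
Why: Acid-catalysed epoxide hydrolysis, in which water should open the protonated epoxide at the methyl-bearing carbon (ring B C5) with inversion in the trans-diaxial sense (Fürst–Plattner rule), because the other epoxide carbon is neopentyl and propargylic and keeps its C–O bond, which gives 5-OH anti and 6-OH syn to 3-OH.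

Step 9
Reactants: 10 ethynyl triol
Product: 11 (1S,2R,4S)-4-(TBS-oxy)-1-ethynyl-2,6,6-trimethylcyclohexane-1,2-diol
Conditions: TBSCl (1.1 equiv), imidazole, DMF, 0 °C → rt
Reagents that add atoms: tert-butyldimethylsilyl chloride, CC(C)(C)[Si](C)(C)Cl
Why: Selective silylation of the only secondary hydroxyl, both tertiary hydroxyls being too hindered for this reagent.

Step 10
Reactants: 12 (E)-3-methylpent-2-en-4-yn-1-ol
Product: 13 (E)-tert-butyldimethyl[(3-methylpent-2-en-4-yn-1-yl)oxy]silane
Conditions: TBSCl, imidazole, CH2Cl2, rt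
Reagents that add atoms: tert-butyldimethylsilyl chloride, CC(C)(C)[Si](C)(C)Cl
Why: Standard silylation of a primary alcohol, alkene geometry untouched.

Step 11
Reactants: 13 silylated enynol
Product: 15 (E)-5-(TBS-oxy)-3-methylpent-3-enal, via dienylborane 14 (not isolated)
Conditions: (c-C6H11)2BH (from BH3·SMe2 and cyclohexene), THF, 0 °C; then H2O2, pH 7 phosphate buffer, 0 °C; used crude
Reagents that add atoms: hydrogen peroxide, OO
Why: Anti-Markovnikov hydration of a terminal alkyne by hydroboration–oxidation, in which the hindered dialkylborane adds once, syn and with boron on the terminal carbon, far faster than to the trisubstituted alkene, and the dienol released on buffered oxidation should protonate kinetically at the α-carbon to give the β,γ-unsaturated aldehyde with the E alkene intact.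

Step 12
Reactants: 11 ring B alkyne; 15 aldehyde
Product: 16 (5E)-1-[(1S,2R,4S)-RB]-7-(TBS-oxy)-5-methylhept-5-en-1-yn-3-ol, both C3 epimers
Conditions: 11, EtMgBr (3.1 equiv), THF, 0 → 40 °C; then 15 (1.3 equiv), −20 → 0 °C; aq. NH4Cl
Reagents that add atoms: none
Why: Addition of an alkynylmagnesium reagent to an aldehyde, in which the weakly basic bromomagnesium acetylide bis-alkoxide should add 1,2 faster than it enolises the sensitive aldehyde; the new carbinol centre is not controlled and both epimers are carried.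

Step 13
Reactants: 16 propargylic alcohol
Product: 17 (1E,5E)-1-[(1R,2R,4S)-RB]-7-(TBS-oxy)-5-methylhepta-1,5-dien-3-ol, both C3 epimers
Conditions: NaAlH2(OCH2CH2OMe)2 (5 equiv), THF, 0 °C → rt; aq. KNaC4H4O6
Reagents that add atoms: none
Why: trans-Hydroalumination of a propargylic alcohol, in which alkoxide-bound aluminium delivers hydride intramolecularly and protonolysis of the vinylalanate should give only the E alkene, with silyl ethers and the trisubstituted alkene inert.

Step 14
Reactants: 17 allylic alcohol; 18 propiolic acid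
Product: 19 (1E,5E)-1-[(1R,2R,4S)-RB]-7-(TBS-oxy)-5-methylhepta-1,5-dien-3-yl prop-2-ynoate, both C3 epimers
Conditions: 18 (1.5 equiv), DCC (1.5 equiv), DMAP (5 mol%), CH2Cl2, −20 → 0 °C
Reagents that add atoms: none
Why: Steglich esterification of the only secondary hydroxyl, the tertiary hydroxyls being unreactive, with low temperature and little DMAP to limit amine addition to the ynoate.

Step 15
Reactants: 19 propiolate ester
Product: 20 3-[(E)-2-((1R,2R,4S)-RB)ethenyl]-5-[(E)-4-(TBS-oxy)-2-methylbut-2-en-1-yl]furan-2(5H)-one, both lactone C5 epimers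
Conditions: second-generation Grubbs catalyst RuCl2(=CHPh)(PCy3)(H2IMes) (15 mol%, in two portions), toluene (0.05 M), 80 °C, argon, no ethylene
Reagents that add atoms: none
Why: Proposed new method: the ruthenium alkylidene should enter at the disubstituted alkene of 19 and form an alkylidene on the future lactone C4, which adds to the terminal alkyne and leaves a vinylcarbene on the outer alkyne carbon; this carbene turns over by metathesis with the alkene of the next molecule of 19, taking its CH–ring B end as the new arm double bond and regenerating the C4 alkylidene, so the change is an isomerisation that needs no ethylene (a cycle in which a ring B-substituted alkylidene adds first to the alkyne gives the same product). The closest known reaction type is ring-closing metathesis of 1,6-enynes to 1-vinylcycloalkenes with this catalyst; an ester tether with the alkyne on the acyl side combined with an internal alkene next to a quaternary carbinol has not been shown. The only ring closed is the lactone, by 5-exo closure through the new C3=C4 bond rather than endo closure to a six-membered pyranone. No stereocentre is formed, and the epimeric lactone C5 and the ring B centres are untouched. The step needs exo regiochemistry, E geometry of the new arm alkene and chemoselection against the trisubstituted side-chain alkene; the 1,6-spacing of alkyne and alkene, the bulk of the quaternary ring B C6 and the inertness of trisubstituted allylic silyl ethers should secure these, while the free tertiary allylic 6-OH can guide the catalyst to the hindered alkene by hydrogen bonding to its chloride ligands. Heating in toluene gives access to the s-cis ester conformer needed for closure, and the absence of ethylene keeps ring B from being lost as a vinyl fragment.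

Step 16
Reactants: 20 butenolide
Product: 23 (5Z)-5-[(E)-4-(TBS-oxy)-2-methylbut-2-en-1-ylidene]-3-[(E)-2-((1R,2R,4S)-RB)ethenyl]furan-2(5H)-one, via silyloxyfuran 21 (not isolated), via bromolactone 22 (not isolated)
Conditions: i-Pr3SiOTf (1.2 equiv), Et3N (1.5 equiv), CH2Cl2, 0 °C; then THF, NBS (1.05 equiv), −78 °C; then DBU (2 equiv), −78 °C → rt
Reagents that add atoms: none
Why: Net dehydrogenation through a 2-silyloxyfuran, in which enol silylation at lactone C5–H (the hindered silyl triflate should spare the tertiary alcohols), electrophilic bromination of the furan at C5 and dehydrobromination toward the side-chain CH2 should give the exocyclic alkene, Z being favoured because it keeps the chain away from lactone C4–H, and the epimeric centre disappears.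

Step 17
Reactants: 23 ylidene butenolide
Product: 24 (5Z)-5-[(E)-4-hydroxy-2-methylbut-2-en-1-ylidene]-3-[(E)-2-((1R,2R,4S)-RB)ethenyl]furan-2(5H)-one
Conditions: HF·pyridine, pyridine, THF, 0 °C
Reagents that add atoms: none
Why: Fluoride-mediated desilylation under buffered conditions, selective for the primary allylic silyl ether over the hindered secondary one on ring B.

Step 18
Reactants: 24 primary allylic alcohol
Product: 25 (2E,4Z)-3-methyl-4-{4-[(E)-2-((1R,2R,4S)-RB)ethenyl]-5-oxofuran-2(5H)-ylidene}but-2-enal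
Conditions: MnO2 (activated, 20 equiv), CH2Cl2, rt
Reagents that add atoms: none
Why: MnO2 oxidation, specific for the allylic primary alcohol, with tertiary alcohols, silyl ether and enol lactone inert.

Step 19
Reactants: 25 dienal; 26 (triphenylphosphoranylidene)acetaldehyde
Product: 27 (2E,4E,6Z)-5-methyl-6-{4-[(E)-2-((1R,2R,4S)-RB)ethenyl]-5-oxofuran-2(5H)-ylidene}hexa-2,4-dienal
Conditions: 26 (1.2 equiv), toluene, 60 °C
Reagents that add atoms: none
Why: Wittig olefination with a stabilised formylmethylene ylide (two-carbon vinylogation), E-selective and neutral so that the enol lactone and free hydroxyls are tolerated, with only a small excess of ylide to limit a second homologation.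

Step 20
Reactants: 5 enol triflate; 12 (E)-3-methylpent-2-en-4-yn-1-ol
Product: 28 (E)-5-RA-3-methylpent-2-en-4-yn-1-ol
Conditions: Pd(PPh3)4 (5 mol%), CuI (10 mol%), Et3N, DMF, rt
Reagents that add atoms: none
Why: Sonogashira coupling of the vinyl triflate with the terminal enyne, which tolerates the free primary alcohol and retains the E alkene of 12.

Step 21
Reactants: 28 ring A enynol
Product: 29 5-{[(E)-5-RA-3-methylpent-2-en-4-yn-1-yl]sulfanyl}-1-phenyl-1H-tetrazole
Conditions: 1-phenyl-1H-tetrazole-5-thiol, PPh3, DIAD, THF, 0 °C → rt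
Reagents that add atoms: 1-phenyl-1H-tetrazole-5-thiol, Sc1nnnn1-c1ccccc1
Why: Mitsunobu thioetherification of a primary allylic alcohol by SN2 displacement, without allylic transposition.

Step 22
Reactants: 29 sulfide
Product: 30 5-{[(E)-5-RA-3-methylpent-2-en-4-yn-1-yl]sulfonyl}-1-phenyl-1H-tetrazole
Conditions: (NH4)6Mo7O24·4H2O (10 mol%), 30% H2O2, EtOH, 0 °C → rt
Reagents that add atoms: hydrogen peroxide, OO
Why: Molybdate-catalysed sulfide-to-sulfone oxidation with H2O2, which should spare the enyne, the trisubstituted alkene and the silyl ether.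

Step 23
Reactants: 27 trienal; 30 ring A sulfone
Product: 32 bis-TBS ether of the target (silyl ethers on ring A 3-OH and ring B 3-OH, all-E chain, Z ylidene), via Z isomer 31 (not isolated)
Conditions: 30 (1.5 equiv), NaN(SiMe3)2 (1.45 equiv), THF, −78 °C; then 27, −78 → −20 °C; then I2 (cat.), benzene, rt, daylight
Reagents that add atoms: none
Why: Julia–Kocienski olefination, in which the preformed allylic sulfonyl anion should add to the trienal faster than it is protonated by the hindered tertiary hydroxyls, Smiles rearrangement with loss of SO2 and aryloxide gives the new C=C as an E/Z mixture, and iodine-catalysed equilibration of the crude polyene should converge on the all-E chain while the favoured Z ylidene is kept.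

Step 24
Reactants: 32 bis-silyl ether
Product: 33 CNP0163979.1
Conditions: HF·pyridine, pyridine, THF, 0 °C → rt
Reagents that add atoms: none
Why: Fluoride-mediated cleavage of both secondary silyl ethers under pyridine-buffered conditions, mild enough for the enol lactone, the polyene and the tertiary allylic alcohol, with no stereocentre affected.

Compound list
1 | ketoisophorone (2,6,6-trimethylcyclohex-2-ene-1,4-dione) | CC1=CC(=O)CC(C)(C)C1=O | starting material
2 | (R)-levodione, (6R)-2,2,6-trimethylcyclohexane-1,4-dione | C[C@@H]1CC(=O)CC(C)(C)C1=O | intermediate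
3 | (4R,6R)-actinol, (4R,6R)-4-hydroxy-2,2,6-trimethylcyclohexanone | C[C@@H]1C[C@@H](O)CC(C)(C)C1=O | intermediate
4 | (4R,6R)-4-(TBS-oxy)-2,2,6-trimethylcyclohexanone | C[C@@H]1C[C@@H](O[Si](C)(C)C(C)(C)C)CC(C)(C)C1=O | intermediate
5 | (R)-4-(TBS-oxy)-2,6,6-trimethylcyclohex-1-en-1-yl trifluoromethanesulfonate | CC1=C(OS(=O)(=O)C(F)(F)F)C(C)(C)C[C@H](O[Si](C)(C)C(C)(C)C)C1 | intermediate
6 | trimethylsilylacetylene | C#C[Si](C)(C)C | starting material
7 | (R)-tert-butyldimethyl{[3,5,5-trimethyl-4-(trimethylsilylethynyl)cyclohex-3-en-1-yl]oxy}silane | CC1=C(C#C[Si](C)(C)C)C(C)(C)C[C@H](O[Si](C)(C)C(C)(C)C)C1 | intermediate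
8 | (R)-4-ethynyl-3,5,5-trimethylcyclohex-3-en-1-ol | CC1=C(C#C)C(C)(C)C[C@H](O)C1 | intermediate
9 | (1S,3S,6S)-6-ethynyl-1,5,5-trimethyl-7-oxabicyclo[4.1.0]heptan-3-ol (epoxide cis to OH) | C#C[C@@]12C(C)(C)C[C@H](O)C[C@]1(C)O2 | intermediate
10 | (1S,2R,4S)-1-ethynyl-2,6,6-trimethylcyclohexane-1,2,4-triol | C#C[C@@]1(O)C(C)(C)C[C@H](O)C[C@@]1(C)O | intermediate
11 | (1S,2R,4S)-4-(TBS-oxy)-1-ethynyl-2,6,6-trimethylcyclohexane-1,2-diol | C#C[C@@]1(O)C(C)(C)C[C@H](O[Si](C)(C)C(C)(C)C)C[C@@]1(C)O | intermediate
12 | (E)-3-methylpent-2-en-4-yn-1-ol | C#C/C(C)=C/CO | starting material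
13 | (E)-tert-butyldimethyl[(3-methylpent-2-en-4-yn-1-yl)oxy]silane | C#C/C(C)=C/CO[Si](C)(C)C(C)(C)C | intermediate
14 | dicyclohexyl[(1E,3E)-5-(TBS-oxy)-3-methylpenta-1,3-dien-1-yl]borane | CC(C)(C)[Si](C)(C)OC/C=C(C)/C=C/B(C1CCCCC1)C1CCCCC1 | intermediate (not isolated)
15 | (E)-5-(TBS-oxy)-3-methylpent-3-enal | O=CC/C(C)=C/CO[Si](C)(C)C(C)(C)C | intermediate
16 | (5E)-1-[(1S,2R,4S)-RB]-7-(TBS-oxy)-5-methylhept-5-en-1-yn-3-ol, both C3 epimers | CC(C)(C)[Si](C)(C)OC/C=C(C)/CC(O)C#C[C@@]1(O)C(C)(C)C[C@H](O[Si](C)(C)C(C)(C)C)C[C@@]1(C)O | intermediate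
17 | (1E,5E)-1-[(1R,2R,4S)-RB]-7-(TBS-oxy)-5-methylhepta-1,5-dien-3-ol, both C3 epimers | CC(C)(C)[Si](C)(C)OC/C=C(C)/CC(O)/C=C/[C@@]1(O)C(C)(C)C[C@H](O[Si](C)(C)C(C)(C)C)C[C@@]1(C)O | intermediate
18 | propiolic acid | C#CC(=O)O | starting material
19 | propiolate ester of 17 (metathesis precursor), both epimers at the ester-bearing carbon | C#CC(=O)OC(C/C(C)=C/CO[Si](C)(C)C(C)(C)C)/C=C/[C@@]1(O)C(C)(C)C[C@H](O[Si](C)(C)C(C)(C)C)C[C@@]1(C)O | intermediate
20 | 3-[(E)-2-((1R,2R,4S)-RB)ethenyl]-5-[(E)-4-(TBS-oxy)-2-methylbut-2-en-1-yl]furan-2(5H)-one, both lactone C5 epimers | CC(C)(C)[Si](C)(C)OC/C=C(C)/CC1C=C(/C=C/[C@@]2(O)C(C)(C)C[C@H](O[Si](C)(C)C(C)(C)C)C[C@@]2(C)O)C(=O)O1 | intermediate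
21 | 2-(triisopropylsilyloxy)furan derived from 20 (3-arm and 5-side chain unchanged) | CC(C)[Si](C(C)C)(C(C)C)Oc1oc(C/C(C)=C/CO[Si](C)(C)C(C)(C)C)cc1/C=C/[C@@]1(O)C(C)(C)C[C@H](O[Si](C)(C)C(C)(C)C)C[C@@]1(C)O | intermediate (not isolated)
22 | 5-bromo derivative of 20 (bromine on lactone C5), both epimers | CC(C)(C)[Si](C)(C)OC/C=C(C)/CC1(Br)C=C(/C=C/[C@@]2(O)C(C)(C)C[C@H](O[Si](C)(C)C(C)(C)C)C[C@@]2(C)O)C(=O)O1 | intermediate (not isolated)
23 | (5Z)-5-[(E)-4-(TBS-oxy)-2-methylbut-2-en-1-ylidene]-3-[(E)-2-((1R,2R,4S)-RB)ethenyl]furan-2(5H)-one | CC(C)(C)[Si](C)(C)OC/C=C(C)/C=C1C=C(/C=C/[C@@]2(O)C(C)(C)C[C@H](O[Si](C)(C)C(C)(C)C)C[C@@]2(C)O)C(=O)O/1 | intermediate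
24 | (5Z)-5-[(E)-4-hydroxy-2-methylbut-2-en-1-ylidene]-3-[(E)-2-((1R,2R,4S)-RB)ethenyl]furan-2(5H)-one | OC/C=C(C)/C=C1C=C(/C=C/[C@@]2(O)C(C)(C)C[C@H](O[Si](C)(C)C(C)(C)C)C[C@@]2(C)O)C(=O)O/1 | intermediate
25 | (2E,4Z)-3-methyl-4-{4-[(E)-2-((1R,2R,4S)-RB)ethenyl]-5-oxofuran-2(5H)-ylidene}but-2-enal | O=C/C=C(C)/C=C1C=C(/C=C/[C@@]2(O)C(C)(C)C[C@H](O[Si](C)(C)C(C)(C)C)C[C@@]2(C)O)C(=O)O/1 | intermediate
26 | (triphenylphosphoranylidene)acetaldehyde | O=CC=P(c1ccccc1)(c1ccccc1)c1ccccc1 | starting material
27 | (2E,4E,6Z)-5-methyl-6-{4-[(E)-2-((1R,2R,4S)-RB)ethenyl]-5-oxofuran-2(5H)-ylidene}hexa-2,4-dienal | O=C/C=C/C=C(C)/C=C1C=C(/C=C/[C@@]2(O)C(C)(C)C[C@H](O[Si](C)(C)C(C)(C)C)C[C@@]2(C)O)C(=O)O/1 | intermediate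
28 | (E)-5-RA-3-methylpent-2-en-4-yn-1-ol | CC1=C(C#C/C(C)=C/CO)C(C)(C)C[C@H](O[Si](C)(C)C(C)(C)C)C1 | intermediate
29 | 5-{[(E)-5-RA-3-methylpent-2-en-4-yn-1-yl]sulfanyl}-1-phenyl-1H-tetrazole | CC1=C(C#C/C(C)=C/CSc2nnnn2-c2ccccc2)C(C)(C)C[C@H](O[Si](C)(C)C(C)(C)C)C1 | intermediate
30 | 5-{[(E)-5-RA-3-methylpent-2-en-4-yn-1-yl]sulfonyl}-1-phenyl-1H-tetrazole | CC1=C(C#C/C(C)=C/CS(=O)(=O)c2nnnn2-c2ccccc2)C(C)(C)C[C@H](O[Si](C)(C)C(C)(C)C)C1 | intermediate
31 | isomer of 32 with Z geometry at the double bond made in step 23 | CC1=C(C#C/C(C)=C/C=C\C=C\C=C(C)\C=C2C=C(/C=C/[C@@]3(O)C(C)(C)C[C@H](O[Si](C)(C)C(C)(C)C)C[C@@]3(C)O)C(=O)O\2)C(C)(C)C[C@H](O[Si](C)(C)C(C)(C)C)C1 | intermediate (not isolated)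
32 | bis-TBS ether of the target (ring A 3-OTBS, ring B 3-OTBS) | CC1=C(C#C/C(C)=C/C=C/C=C/C=C(C)/C=C2C=C(/C=C/[C@@]3(O)C(C)(C)C[C@H](O[Si](C)(C)C(C)(C)C)C[C@@]3(C)O)C(=O)O/2)C(C)(C)C[C@H](O[Si](C)(C)C(C)(C)C)C1 | intermediate
33 | CNP0163979.1, (5Z)-3-{(E)-2-[(1R,2R,4S)-1,2,4-trihydroxy-2,6,6-trimethylcyclohexyl]ethenyl}-5-{(2E,4E,6E,8E)-11-[(R)-4-hydroxy-2,6,6-trimethylcyclohex-1-en-1-yl]-2,9-dimethylundeca-2,4,6,8-tetraen-10-yn-1-ylidene}furan-2(5H)-one | CC1=C(C#C/C(C)=C/C=C/C=C/C=C(C)/C=C2C=C(/C=C/[C@@]3(O)C(C)(C)C[C@H](O)C[C@@]3(C)O)C(=O)O/2)C(C)(C)C[C@H](O)C1 | target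

Total step count: 24 steps.
Longest linear sequence: 19 steps (steps 1–9, 12–19, 23 and 24).

Steps most likely to fail

1. Step 15. The catalyst may stall after ring closure, because the conjugated vinylcarbene, held by the lactone carbonyl, may fail to exchange with the hindered internal alkene; the terminal ynoate may also oligomerise before the ester reaches its s-cis conformer. The fallback leaves the route at aldehyde 15 and alkyne 11 and returns at butenolide 20, so that steps 12 to 15 are bypassed. Methyl propiolate, lithiated with LiN(i-Pr)2 in THF at −78 °C, adds to 15 to give methyl (E)-4-hydroxy-8-(TBS-oxy)-6-methyloct-6-en-2-ynoate F1. Palladium-catalysed syn-hydrostannation (Bu3SnH, Pd(PPh3)4) should place tin on the α-carbon and give methyl (2E,6E)-4-hydroxy-8-(TBS-oxy)-6-methyl-2-(tributylstannyl)octa-2,6-dienoate F2, which lactonises with loss of methanol (PPTS if needed) to 3-(tributylstannyl)-5-[(E)-4-(TBS-oxy)-2-methylbut-2-en-1-yl]furan-2(5H)-one F3. Hydrozirconation of 11 with Cp2Zr(H)Cl (excess, to cover the two hydroxyls) and iodinolysis gives (1R,2R,4S)-4-(TBS-oxy)-1-[(E)-2-iodoethenyl]-2,6,6-trimethylcyclohexane-1,2-diol F4. Stille coupling of F3 with F4 (Pd2(dba)3, AsPh3, CuI, NMP) forms the bond between lactone C3 and the arm and delivers 20.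

2. Step 16. Silylation may spread to the tertiary hydroxyls, bromine may be delivered to the arm diene instead of furan C5, or the base may open the enol lactone once it has formed. The fallback leaves from 20 and returns at 23, replacing halogenation and dehydrohalogenation by oxygenation and dehydration. Silyloxyfuran 21 is made as before and oxidised with dimethyldioxirane in acetone at −78 °C to the 5-hydroxy derivative of 20 (hydroxyl on lactone C5) F5. Acetylation of this hemiketal hydroxyl (Ac2O, Et3N, DMAP cat.) gives the 5-acetoxy derivative of 20 F6, and DBU-induced loss of acetic acid gives 23.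

3. Step 23. Proton transfer from the free tertiary hydroxyls or attack on the enol lactone may consume the sulfonyl anion, and the allylic anion may scramble the neighbouring double bonds so that equilibration does not converge on one isomer. The fallback leaves from dienal 25 and ring A enynol 28 and returns at 32, so that steps 19 and 21 to 23 are bypassed. Takai olefination of 25 (CrCl2, CHI3, THF, 0 °C) gives the (1E,3E,5Z)-iodotriene with iodine on the new terminal carbon F7. Oxidation of 28 with MnO2 gives (E)-5-RA-3-methylpent-2-en-4-ynal F8, and olefination with Bu3SnCHBr2, CrCl2 and LiI gives tributyl[(1E,3E)-6-RA-4-methylhexa-1,3-dien-5-yn-1-yl]stannane F9. Stille coupling of F7 with F9 (Pd2(dba)3, AsPh3, NMP, rt) joins the two halves with retention of all alkene geometries and gives 32.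

Further compounds
F1 | step 15 | methyl (E)-4-hydroxy-8-(TBS-oxy)-6-methyloct-6-en-2-ynoate | COC(=O)C#CC(O)C/C(C)=C/CO[Si](C)(C)C(C)(C)C
F2 | step 15 | methyl (2E,6E)-4-hydroxy-8-(TBS-oxy)-6-methyl-2-(tributylstannyl)octa-2,6-dienoate | COC(=O)/C(=C\C(O)C/C(C)=C/CO[Si](C)(C)C(C)(C)C)[Sn](CCCC)(CCCC)CCCC
F3 | step 15 | 3-(tributylstannyl)-5-[(E)-4-(TBS-oxy)-2-methylbut-2-en-1-yl]furan-2(5H)-one | CCCC[Sn](CCCC)(CCCC)C1=CC(C/C(C)=C/CO[Si](C)(C)C(C)(C)C)OC1=O
F4 | step 15 | (1R,2R,4S)-4-(TBS-oxy)-1-[(E)-2-iodoethenyl]-2,6,6-trimethylcyclohexane-1,2-diol | I/C=C/[C@@]1(O)C(C)(C)C[C@H](O[Si](C)(C)C(C)(C)C)C[C@@]1(C)O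
F5 | step 16 | 5-hydroxy derivative of 20 (hydroxyl on lactone C5) | CC(C)(C)[Si](C)(C)OC/C=C(C)/CC1(O)C=C(/C=C/[C@@]2(O)C(C)(C)C[C@H](O[Si](C)(C)C(C)(C)C)C[C@@]2(C)O)C(=O)O1
F6 | step 16 | 5-acetoxy derivative of 20 (acetate on lactone C5) | CC(=O)OC1(C/C(C)=C/CO[Si](C)(C)C(C)(C)C)C=C(/C=C/[C@@]2(O)C(C)(C)C[C@H](O[Si](C)(C)C(C)(C)C)C[C@@]2(C)O)C(=O)O1
F7 | step 23 | (5Z)-5-[(2E,4E)-5-iodo-2-methylpenta-2,4-dien-1-ylidene]-3-[(E)-2-((1R,2R,4S)-RB)ethenyl]furan-2(5H)-one | I/C=C/C=C(C)/C=C1C=C(/C=C/[C@@]2(O)C(C)(C)C[C@H](O[Si](C)(C)C(C)(C)C)C[C@@]2(C)O)C(=O)O/1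
F8 | step 23 | (E)-5-RA-3-methylpent-2-en-4-ynal | CC1=C(C#C/C(C)=C/C=O)C(C)(C)C[C@H](O[Si](C)(C)C(C)(C)C)C1
F9 | step 23 | tributyl[(1E,3E)-6-RA-4-methylhexa-1,3-dien-5-yn-1-yl]stannane | CC1=C(C#C/C(C)=C/C=C/[Sn](CCCC)(CCCC)CCCC)C(C)(C)C[C@H](O[Si](C)(C)C(C)(C)C)C1
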